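1. 5 questions stood on the bench when I handed it over: which flask leads in E, and how much E each of the four holds at the end.

| flask | Q | temperature | remark | time |
|---|---|---|---|---|
| midnight | 0.12 M | 50 °C | run made earlier |  |
| spring | 0.50 M | 72 °C | run made earlier |  |
| south-east | 0.25 M | 80 °C |  | 20 h |
| north | 0.25 M | 60 °C |  | 20 h |
| west | 0.25 M | 40 °C |  | 20 h |
| east | 0.25 M |  | at 80 °C until 4.0 h, from then on at 40 °C | 20 h |

| run | time / h | E / % | Q / % |
|---|---|---|---|
| midnight | 6.00 | 58.5 | 38.8 |
| midnight | 20.0 | 57.7 | 36.9 |
| midnight | 40.0 | 55.6 | 32.8 |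
| midnight | 48.0 | 55.0 | 31.7 |
| midnight | 96.0 | 51.6 | 25.5 |
| midnight | 120 | 50.2 | 23.1 |
| spring | 4.00 | 25.2 | 49.3 |
| spring | 8.00 | 22.6 | 37.1 |
| spring | 12.0 | 20.7 | 28.4 |
| spring | 15.0 | 19.3 | 23.6 |
| spring | 20.0 | 17.5 | 18.8 |
| spring | 25.0 | 16.1 | 15.3 |

(standard deviation of a reading: 0.3 percentage points)

1. which flask leads in amount of E, in percent of the Q charged ("all alike" within 1.5 percentage points) (south-east / north / west / east / all alike)
2. how much E is there at the end, in percent of the Q charged: south-east
3. how much E is there at the end, in percent of the Q charged: north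
4. how much E is there at the end, in percent of the Q charged: west
5. how much E is there at the end, in percent of the Q charged: east

2. In both earlier runs E jumped early and then sank slowly with Q still present. The midnight run showed E 58.5% and Q 38.8% at 6.00 h; the spring run showed E 25.2% and Q 49.3% at 4.00 h.

3. I took each stop for a balance: Q splits into E and an unseen partner in equal amounts, and the two can rejoin. The reading to take was then the charge times the square of E's share, divided by Q's share. It gave 0.106 M at midnight and 0.0644 M in spring.

4. I stretched the logarithm of these readings in proportion to degrees, which gave 0.133 M at 40 °C. This stopping quotient at the west temperature (an apparent equilibrium constant) was what I carried forward. The same stretch gave 0.0538 M at 80 °C.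

5. My note for the next person read: with nothing lost, west stops at E 51.0%. Do not warm west: the quotient at 80 °C is lower than at 40 °C, which with nothing lost puts a fresh charge at 36.9% instead of 51.0%, and the slow sinking seen in both runs comes on top. Do not skip the cooling of east: at 4.0 h the quotient rises from 0.0538 M to 0.133 M, so the balance moves towards E, starting from whatever the hot hours have left.

6. The forecast named west and gave south-east 10%, north 41%, west 72% and east 19.5%. Its west stands higher than my ceiling, and it said of its burst yields: “This assumes the concentration difference doesn't matter”.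

7. The flasks gave west as leader, with south-east 18.3%, north 37.7%, west 51.0% and east 41.5%.

    Q + E → G (k = 0.00661 M⁻¹ h⁻¹, Ea = 100 kJ mol⁻¹)
    Q + L → D (k = 0.0330 M⁻¹ h⁻¹, Ea = 66.0 kJ mol⁻¹)
    Q ⇌ E + L (K = 0.140 M, k = 0.468 h⁻¹, Ea = 87.0 kJ mol⁻¹, ΔH = −25.0 kJ mol⁻¹)
    (constants at 40 °C)

8. In south-east, L fell back 190 times faster than it went on at 0.0118 h. East at its change held Q 43.6%, E 29.2% and L 0.0704 M; bringing that state to my 0.133 M gives E 41.4%, and east ended at 41.5%.

9. Take the neighbour of south-east charged with 0.062 M. My 0.0538 M puts its ceiling at 59.4%. The computed flask held E 43.7%, below that ceiling, beside D 11.5% and G 20.5%.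

The data stem from a simulated flask from invented constants; noise was put on by code.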